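**Retrosynthetic overview**

1. Numbering: C1 = quaternary carbinol carrying C7H2OBz, C2/C3 = acetoxy carbons, C4=C5 = alkene, C6 = benzoyloxy carbon; the target is (1S,2S,3R,6S). The strategy rests on a latent mirror plane through C1 (and C4) of the six-membered ring: C2–C3 and C6–C5 are the two enone arms of an achiral 4-hydroxycyclohexa-2,5-dienone, and the C6 oxygen is cis to the C1 hydroxyl, so one boron atom can span both in a five-membered C1–O–B–O–C6 ring.
2. Late stage: the C6 benzoate comes from selective acylation of a C1/C6 diol freed from an acetonide; the C3 acetate comes from SN2 opening of a C2–C3 epoxide allylic to C4=C5; the alkene comes from the C4 ketone via its enol triflate; the epoxide comes from the surviving enone arm.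
3. Key disconnection: the C6–O bond and the dioxaborolane ring, formed by a boronate-tethered oxa-Michael addition that selects one of the two enantiotopic enone arms of the p-quinol under a chiral amine–thiourea catalyst.
4. The quinol comes from 4-hydroxybenzyl benzoate by iodine(III)/water dearomatisation; the phenol comes from 4-hydroxybenzyl alcohol by dibenzoylation and selective aryl ester cleavage.
5. Ring order: carbocycle (from the arene, step 3), dioxaborolane (step 4), dioxolane by exchange (step 5), oxirane (step 6, opened in step 9).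

Key step: step 4

Assumption: the sense of enone-arm selection by a cinchona thiourea on quinol 5 cannot be assigned with certainty in advance. The route is written with the epi-quinidine-derived catalyst; its pseudoenantiomer (epi-quinine-derived) would be used unchanged if a test reaction shows the (1R,6R) sense.

**Route**

Step 1
Reactants: 1 4-hydroxybenzyl alcohol; 2 benzoyl chloride
Product: 3 4-[(benzoyloxy)methyl]phenyl benzoate
Conditions: BzCl (2.3 equiv), Et3N, DMAP (cat.), CH2Cl2, 0 °C → rt
Reagents that add atoms: benzoyl chloride, O=C(Cl)c1ccccc1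
Why: DMAP-catalysed O-acylation of both hydroxyls should be exhaustive, and capping the phenol removes the free p-hydroxybenzyl motif that could otherwise ionise during esterification.

Step 2
Reactants: 3 4-[(benzoyloxy)methyl]phenyl benzoate
Product: 4 4-hydroxybenzyl benzoate
Conditions: pyrrolidine (1.2 equiv), CH2Cl2, 0 °C → rt; aq. citric acid work-up
Reagents that add atoms: none
Why: Chemoselective aminolysis should cleave only the aryl ester (phenoxide leaving group) and leave the alkyl benzoate, while the aprotic medium, near-stoichiometric amine and acidic quench keep the product phenol un-ionised and so suppress quinone methide formation.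

Step 3
Reactants: 4 4-hydroxybenzyl benzoate
Product: 5 (1-hydroxy-4-oxocyclohexa-2,5-dien-1-yl)methyl benzoate
Conditions: PhI(OAc)2 (1.2 equiv), MeCN–H2O (3:1), 0 °C
Reagents that add atoms: water, O
Why: Iodine(III)-mediated oxidative dearomatisation of a para-substituted phenol, with water captured at the para carbon of the aryloxy-λ3-iodane, should give the achiral p-quinol with no stereocentre to control.

Step 4
Reactants: 5 (1-hydroxy-4-oxocyclohexa-2,5-dien-1-yl)methyl benzoate; 6 phenylboronic acid
Product: 8 [(1S,6S)-4-oxo-1,6-(phenylboranediyldioxy)cyclohex-2-en-1-yl]methyl benzoate (cis-fused 2-phenyl-1,3,2-dioxaborolane), via quinol boronic hemiester 7 (not isolated)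
Conditions: PhB(OH)2 (1.2 equiv), 9-amino-9-deoxy-epi-quinidine N′-[3,5-bis(trifluoromethyl)phenyl]thiourea (10 mol%), 4 Å MS, toluene, rt; filtered, concentrated and used directly
Reagents that add atoms: phenylboronic acid, OB(O)c1ccccc1
Why: The tertiary C1–OH condenses with the boronic acid to hemiester 7; the quinuclidine nitrogen then activates the remaining B–OH as an amine–boronate complex while the thiourea hydrogen-bonds the dienone carbonyl, the boron-bound oxygen adds to C6 of one enone arm, and the enolate is protonated at C5. The closest known reaction type is the amine–thiourea-catalysed oxa-Michael addition of boronic acid hemiesters to γ-hydroxy-α,β-enones, alongside the acetalisation/oxa-Michael desymmetrisations of p-quinols. The one ring closed, the 1,3,2-dioxaborolane C1–O–B–O–C6, forms in a 5-exo-trig mode. The tether can reach C6 only on the face carrying the C1 oxygen, so the fusion is cis, and the catalyst's choice between the two enantiotopic arms therefore fixes C1 and C6 together as (1S,6S). The step needs enantiotopic-group selectivity, which rests on the bifunctional catalyst, and mono-addition, which the substrate secures because after closure boron carries no further OH to deliver to the second arm (C2=C3–C4=O). Molecular sieves drive hemiester formation, and the non-polar solvent at rt limits the uncatalysed background reaction and retro-Michael erosion.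

Step 5
Reactants: 8 [(1S,6S)-4-oxo-1,6-(phenylboranediyldioxy)cyclohex-2-en-1-yl]methyl benzoate
Product: 10 [(1S,6S)-1,6-(isopropylidenedioxy)-4-oxocyclohex-2-en-1-yl]methyl benzoate, via cis-diol enone 9 (not isolated)
Conditions: pinacol (1.1 equiv), CH2Cl2, rt; then Me2C(OMe)2, CSA (cat.), 0 °C → rt
Reagents that add atoms: 2,2-dimethoxypropane, COC(C)(C)OC
Why: Boronate transesterification onto pinacol (giving the more stable pinacol ester) should release the cis-diol, which is trapped at once by acid-catalysed transketalisation, and the non-basic conditions avoid retro-oxa-Michael loss of the C6 oxygen so that C1 and C6 are untouched.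

Step 6
Reactants: 10 [(1S,6S)-1,6-(isopropylidenedioxy)-4-oxocyclohex-2-en-1-yl]methyl benzoate
Product: 11 [(1S,2S,3R,6S)-2,3-epoxy-1,6-(isopropylidenedioxy)-4-oxocyclohexyl]methyl benzoate
Conditions: t-BuOOH (decane), DBU (0.5 equiv), CH2Cl2, 0 °C
Reagents that add atoms: tert-butyl hydroperoxide, CC(C)(C)OO
Why: Weitz–Scheffer nucleophilic epoxidation in which the peroxide anion should add to C2 anti to the allylic C1–O bond, on the face away from the cis-fused dioxolane, and the enolate closes on the same face, placing the C2/C3 epoxide trans to the C1 and C6 oxygens.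

Step 7
Reactants: 11 [(1S,2S,3R,6S)-2,3-epoxy-1,6-(isopropylidenedioxy)-4-oxocyclohexyl]methyl benzoate
Product: 12 [(1S,2S,3R,6S)-2,3-epoxy-1,6-(isopropylidenedioxy)-4-(trifluoromethylsulfonyloxy)cyclohex-4-en-1-yl]methyl benzoate
Conditions: LiHMDS added to 11 and Comins' reagent, THF, −78 °C
Reagents that add atoms: Comins' reagent [N-(5-chloropyridin-2-yl)-bis(trifluoromethanesulfonyl)imide], O=S(=O)(N(c1ccc(Cl)cn1)S(=O)(=O)C(F)(F)F)C(F)(F)F
Why: Kinetic deprotonation can occur only at C5 (the C3 hydrogen sits on the oxirane), and O-sulfonylation of the lithium enolate by the in-situ triflating agent at −78 °C should outrun E1cB loss of the C6 oxygen.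

Step 8
Reactants: 12 [(1S,2S,3R,6S)-2,3-epoxy-1,6-(isopropylidenedioxy)-4-(trifluoromethylsulfonyloxy)cyclohex-4-en-1-yl]methyl benzoate
Product: 13 [(1S,2S,3S,6S)-2,3-epoxy-1,6-(isopropylidenedioxy)cyclohex-4-en-1-yl]methyl benzoate
Conditions: Pd(PPh3)4 (5 mol%), LiCl, Bu3SnH (1.05 equiv, slow addition), THF, 0 °C → rt
Reagents that add atoms: none
Why: Palladium-catalysed hydride reduction of the vinyl triflate (oxidative addition, tin-to-palladium hydride transfer, reductive elimination) should give the C4=C5 alkene, since C–OTf oxidative addition is faster than ionisation of the hindered allylic epoxide and the hydride is kept limiting; no stereocentre is touched.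

Step 9
Reactants: 13 [(1S,2S,3S,6S)-2,3-epoxy-1,6-(isopropylidenedioxy)cyclohex-4-en-1-yl]methyl benzoate
Product: 14 [(1R,2S,3R,6S)-3-acetoxy-2-hydroxy-1,6-(isopropylidenedioxy)cyclohex-4-en-1-yl]methyl benzoate
Conditions: AcOH, NaOAc, rt → 40 °C
Reagents that add atoms: acetic acid, CC(=O)O
Why: Acid-assisted SN2 opening of the vinyl epoxide by acetate should occur at the allylic C3 (C2 is neopentyl-like next to the fully substituted C1), and backside attack inverts C3 so that the new C3–OAc is trans to C2–OH and cis to the C1 oxygen.

Step 10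
Reactants: 14 [(1R,2S,3R,6S)-3-acetoxy-2-hydroxy-1,6-(isopropylidenedioxy)cyclohex-4-en-1-yl]methyl benzoate
Product: 15 [(1S,2S,3R,6S)-2,3-diacetoxy-1,6-(isopropylidenedioxy)cyclohex-4-en-1-yl]methyl benzoate
Conditions: Ac2O, pyridine, DMAP (cat.), CH2Cl2, rt
Reagents that add atoms: acetic anhydride, CC(=O)OC(C)=O
Why: DMAP-catalysed acetylation should esterify the hindered secondary C2–OH with retention, and any earlier acetyl migration between O3 and O2 is harmless because both end as acetates.

Step 11
Reactants: 15 [(1S,2S,3R,6S)-2,3-diacetoxy-1,6-(isopropylidenedioxy)cyclohex-4-en-1-yl]methyl benzoate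
Product: 16 [(1S,2S,3R,6S)-2,3-diacetoxy-1,6-dihydroxycyclohex-4-en-1-yl]methyl benzoate
Conditions: TFA–H2O (9:1), CH2Cl2, 0 °C
Reagents that add atoms: none
Why: Acid hydrolysis of the isopropylidene ketal should free the C1/C6 diol, the esters being inert and the short cold exposure limiting acyl migration and allylic ionisation.

Step 12
Reactants: 16 [(1S,2S,3R,6S)-2,3-diacetoxy-1,6-dihydroxycyclohex-4-en-1-yl]methyl benzoate; 2 benzoyl chloride
Product: 17 [(1S,2S,3R,6S)-2,3-diacetoxy-6-(benzoyloxy)-1-hydroxycyclohex-4-en-1-yl]methyl benzoate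
Conditions: BzCl (1.2 equiv), pyridine, CH2Cl2, 0 °C
Reagents that add atoms: benzoyl chloride, O=C(Cl)c1ccccc1
Why: Acylation should take place at the secondary allylic C6–OH with retention, the tertiary C1–OH being too hindered to react under these mild conditions.

**Compound list**

1 | 4-hydroxybenzyl alcohol | OCc1ccc(O)cc1 | starting material
2 | benzoyl chloride | O=C(Cl)c1ccccc1 | starting material
3 | 4-[(benzoyloxy)methyl]phenyl benzoate | O=C(OCc1ccc(OC(=O)c2ccccc2)cc1)c1ccccc1 | intermediate
4 | 4-hydroxybenzyl benzoate | O=C(OCc1ccc(O)cc1)c1ccccc1 | intermediate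
5 | (1-hydroxy-4-oxocyclohexa-2,5-dien-1-yl)methyl benzoate (achiral p-quinol) | O=C1C=CC(O)(COC(=O)c2ccccc2)C=C1 | intermediate
6 | phenylboronic acid | OB(O)c1ccccc1 | starting material
7 | quinol boronic hemiester, (1-{[hydroxy(phenyl)boranyl]oxy}-4-oxocyclohexa-2,5-dien-1-yl)methyl benzoate | O=C1C=CC(COC(=O)c2ccccc2)(OB(O)c2ccccc2)C=C1 | intermediate (not isolated)
8 | [(1S,6S)-4-oxo-1,6-(phenylboranediyldioxy)cyclohex-2-en-1-yl]methyl benzoate (cis-fused phenylboronate) | O=C1C=C[C@@]2(COC(=O)c3ccccc3)OB(c3ccccc3)O[C@H]2C1 | intermediate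
9 | [(1S,6S)-1,6-dihydroxy-4-oxocyclohex-2-en-1-yl]methyl benzoate (cis-diol enone) | O=C1C=C[C@](O)(COC(=O)c2ccccc2)[C@@H](O)C1 | intermediate (not isolated)
10 | [(1S,6S)-1,6-(isopropylidenedioxy)-4-oxocyclohex-2-en-1-yl]methyl benzoate (cis-fused acetonide enone) | O=C1C=C[C@@]2(COC(=O)c3ccccc3)OC(C)(C)O[C@H]2C1 | intermediate
11 | [(1S,2S,3R,6S)-2,3-epoxy-1,6-(isopropylidenedioxy)-4-oxocyclohexyl]methyl benzoate (epoxide trans to the acetonide) | O=C1[C@@H]2O[C@@H]2[C@@]3(COC(=O)c4ccccc4)OC(C)(C)O[C@H]3C1 | intermediate
12 | [(1S,2S,3R,6S)-2,3-epoxy-1,6-(isopropylidenedioxy)-4-(trifluoromethylsulfonyloxy)cyclohex-4-en-1-yl]methyl benzoate | C1=C(OS(=O)(=O)C(F)(F)F)[C@@H]2O[C@@H]2[C@@]3(COC(=O)c4ccccc4)OC(C)(C)O[C@@H]13 | intermediate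
13 | [(1S,2S,3S,6S)-2,3-epoxy-1,6-(isopropylidenedioxy)cyclohex-4-en-1-yl]methyl benzoate (vinyl epoxide) | C1=C[C@@H]2O[C@@H]2[C@@]3(COC(=O)c4ccccc4)OC(C)(C)O[C@@H]13 | intermediate
14 | [(1R,2S,3R,6S)-3-acetoxy-2-hydroxy-1,6-(isopropylidenedioxy)cyclohex-4-en-1-yl]methyl benzoate | C1=C[C@@H](OC(C)=O)[C@H](O)[C@@]2(COC(=O)c3ccccc3)OC(C)(C)O[C@@H]12 | intermediate
15 | [(1S,2S,3R,6S)-2,3-diacetoxy-1,6-(isopropylidenedioxy)cyclohex-4-en-1-yl]methyl benzoate | C1=C[C@@H](OC(C)=O)[C@H](OC(C)=O)[C@@]2(COC(=O)c3ccccc3)OC(C)(C)O[C@@H]12 | intermediate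
16 | [(1S,2S,3R,6S)-2,3-diacetoxy-1,6-dihydroxycyclohex-4-en-1-yl]methyl benzoate | C1=C[C@@H](OC(C)=O)[C@H](OC(C)=O)[C@](O)(COC(=O)c2ccccc2)[C@H]1O | intermediate
17 | [(1S,2S,3R,6S)-2,3-diacetoxy-6-(benzoyloxy)-1-hydroxycyclohex-4-en-1-yl]methyl benzoate | CC(=O)O[C@@H]1C=C[C@H](OC(=O)c2ccccc2)[C@@](O)(COC(=O)c2ccccc2)[C@H]1OC(C)=O | target

**Step count and risks**

Total step count: 12. Longest linear sequence: 12 steps (fully linear from 1).

Steps most likely to fail:

1. Step 4. The catalyst may discriminate poorly between the two enantiotopic enone arms, the oxa-Michael addition may reverse through the achiral quinol and erode enantiomeric purity, and esterification of the tertiary hydroxyl by the boronic acid may be slow. Fallback: setting out from quinol 5, the tether is changed from boron to carbon. A chiral BINOL-derived phosphoric acid (TRIP type, enantiomer chosen to give the 1S,6S series) catalyses hemiacetal formation with isobutyraldehyde and the ensuing oxa-Michael closure to the cis-fused isobutylidene acetal enone F1. Mild aqueous acid (AcOH–H2O) then releases cis-diol enone 9, isolated in this variant, which is ketalised (Me2C(OMe)2, PPTS) to return to the route at acetonide enone 10.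

2. Step 7. β-Elimination of the C6 oxygen from the C4–C5 enolate (E1cB opening of the dioxolane, followed by aromatisation) may outrun O-sulfonylation. Fallback: setting out from epoxy ketone 11, the ketone is reduced (NaBH4, MeOH, 0 °C) to the epoxy alcohol F2, either C4 epimer being usable. F2 is dehydrated with Martin sulfurane (CH2Cl2, rt) towards C5, the only neighbouring carbon with a removable hydrogen. This gives vinyl epoxide 13 directly, where the route is rejoined, with no enolate and no palladium hydride involved.

3. Step 8. Once the triflate is consumed, palladium(0) may ionise the allylic C3–O bond of the product epoxide and the resulting π-allyl complex may be reduced by the stannane, losing the C3 oxygen. Fallback: setting out from enol triflate 12, the order of events is reversed. Acetate opening at C3 (AcOH, NaOAc) gives the hydroxy acetate triflate F3, and acetylation (Ac2O, pyridine, DMAP) gives the diacetate triflate F4. Only then is the triflate reduced (Pd(PPh3)4, LiCl, Bu3SnH, THF), at a stage where the only allylic leaving group is an acetate, which ionises far more slowly than an epoxide. This returns to the route at diacetate 15.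

**Further compounds**

F1 | step 4 | [(1S,6S)-1,6-(2-methylpropylidenedioxy)-4-oxocyclohex-2-en-1-yl]methyl benzoate (cis-fused isobutylidene acetal, drawn as the exo-isopropyl epimer; the acetal centre is lost on hydrolysis) | O=C1C=C[C@@]2(COC(=O)c3ccccc3)O[C@H](C(C)C)O[C@H]2C1
F2 | step 7 | [(1S,2S,6S)-2,3-epoxy-4-hydroxy-1,6-(isopropylidenedioxy)cyclohexyl]methyl benzoate (epoxide trans to the acetonide; C4 epimers) | OC1[C@@H]2O[C@@H]2[C@@]3(COC(=O)c4ccccc4)OC(C)(C)O[C@H]3C1
F3 | step 8 | [(1R,2S,3S,6S)-3-acetoxy-2-hydroxy-1,6-(isopropylidenedioxy)-4-(trifluoromethylsulfonyloxy)cyclohex-4-en-1-yl]methyl benzoate | C1=C(OS(=O)(=O)C(F)(F)F)[C@@H](OC(C)=O)[C@H](O)[C@@]2(COC(=O)c3ccccc3)OC(C)(C)O[C@@H]12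
F4 | step 8 | [(1S,2S,3S,6S)-2,3-diacetoxy-1,6-(isopropylidenedioxy)-4-(trifluoromethylsulfonyloxy)cyclohex-4-en-1-yl]methyl benzoate | C1=C(OS(=O)(=O)C(F)(F)F)[C@@H](OC(C)=O)[C@H](OC(C)=O)[C@@]2(COC(=O)c3ccccc3)OC(C)(C)O[C@@H]12
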